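**Assumption:** the acyl chain of the given SMILES is read as 32 carbon atoms (dotriacontanoyl, C1 carbonyl to C32 methyl). The molecule has no stereocentre and no stereodefined double bond, so no descriptor is needed anywhere in the route.

## Structural features

Basalethanolide A (7) is an ester of two parts: an unbranched, saturated C32 acyl chain (C1 carbonyl, C2–C31 thirty methylene groups, C32 methyl) and tyrosol, whose primary aliphatic oxygen carries the acyl group. The aromatic part is one para-disubstituted benzene ring with a free phenolic hydroxyl opposite the CH2CH2O arm. There is no other ring, no stereocentre and no double bond outside the arene. The fragile groups are the phenol (easily oxidised, and a competing acyl acceptor) and the ester (cleaved by base or transesterification). The real difficulty is the chain: a C32 acid of one exact length is not a commodity, natural wax acids occur as mixtures of homologues that co-crystallise, and thirty identical CH2 groups offer no polar handle for a conventional C–C disconnection. The key step exploits exactly this feature: every CH2–CH2 bond of C2–C32 joins two carbons of the same polarity, so the C11–C12 bond can be formed by union of two primary alkyl radicals, each released from a carboxylate by anodic decarboxylation. The smaller difficulty is acylation of the aliphatic hydroxyl in the presence of the phenol, together with the low solubility and waxy behaviour of all C30+ compounds.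

## Logic of the disconnections

7 ⇒ 5 + 6. The bond cut is the acyl C1–O bond of the ester. It is formed last because 6 carries the oxidisable phenol, which must not be present at the anode, and because 5 is already an acyl donor that needs neither hydrolysis nor activation. The gain is the separation of the aromatic part, a commodity, from the chain. The demand on the forward step is that only the aliphatic hydroxyl of 6 is acylated, that the phenol stays free without a protecting group, and that methanol is removed to drive the equilibrium.

5 ⇒ 1 + 2, through 3 and 4. The bond cut is C11–C12 in the middle of the methylene chain, a bond between two carbons of like polarity. In one sentence, the route is the anodic decarboxylative cross-coupling of 1 with 2. The cut is placed there because the two halves then map onto two commodity acids, and because the halves are unequal and differently functionalised, so the three statistical coupling products differ in size and in number of ester groups. The gain is large: the whole C32 chain with its terminal ester arises in one operation, and each carboxyl carbon serves as a traceless activating group. The demand on the forward step is that 3 and 4 are generated together at high local concentration on one electrode, that they are not oxidised further to cations, that nothing else oxidisable is in the cell, and that the homo-coupled products can be removed. 1, 2 and 6 are commercial and are not disconnected further.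

## Other disconnections considered

Alternative 1: the acyl C1–O bond is cut at the outset, which is the first disconnection that comes to mind. Dotriacontanoic acid A1 and 6 would be joined by a chemoselective esterification (acid catalysis with removal of water, or a lipase). The forward step is sound and short, but it leaves the whole difficulty of the target inside A1. A1 is offered only in research quantities, natural sources deliver it mixed with C30 and C34 homologues that co-crystallise, and any synthesis of A1 must itself make a chain C–C bond. The chosen plan reaches the same acyl-transfer stage with an ester built in one step from two commodity acids, with a chain length fixed by construction.

Alternative 2: the alkyl O–CH2 bond of the ester is cut, so that the acid is the nucleophile and the arene a masked electrophile. 4-(2-Bromoethyl)phenol A2, derived from 6 by exchange of the aliphatic hydroxyl for bromide, would be closed by base through the para carbon of its phenoxide to spiro[2.5]octa-4,7-dien-6-one A3. A1 would then open the cyclopropane of A3 at CH2 in a homoconjugate addition driven by rearomatisation, which creates the ester and the free phenol in the same event. This removes the phenol/alcohol selectivity question, since the phenol does not exist until the ester is formed. It is not preferred for three reasons: A3 is a strained, polymerisation-prone dienone that has to be handled in dilute solution; a weakly nucleophilic fatty acid must compete for A3 with the phenol of the product and of unconsumed A2, which opens a path to aryl ethers and oligomers; and it is longer. Above all it still needs A1, so the chain problem is untouched.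

Alternative 3: a chain C–C bond is cut as an alkene, C13=C14. Methyl (13Z)-docos-13-enoate A4 and icos-1-ene A5 would undergo olefin cross-metathesis with the second-generation Grubbs catalyst to methyl dotriacont-13-enoate A6 (E/Z mixture), which would be hydrogenated to 5. This also builds the chain from commodity lipids. However, cross-metathesis of an internal with a terminal alkene is statistical over many more partners than a radical cross-coupling of two species, so A6 would have to be taken out of a mixture of alkenes of similar polarity. Ruthenium hydride species formed on catalyst decay can move double bonds along the chain and so create C31 and C33 homologues, which after hydrogenation could not be separated from 5. A hydrogenation step is also added. In the anodic coupling the chain length is fixed by the two acids, because primary alkyl radicals do not rearrange, and only three products differing in the number of ester groups are expected.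

Key step: step 1

## Route

Step 1
Reactants: 1 docosanoic acid (behenic acid); 2 12-methoxy-12-oxododecanoic acid (monomethyl dodecanedioate)
Product: 5 methyl dotriacontanoate, via henicosyl radical 3 (not isolated), via 11-methoxy-11-oxoundecyl radical 4 (not isolated)
Conditions: Pt anode, Pt cathode, undivided cell, constant current (ca. 0.2 A cm−2, ca. 1.3 F per mol of acid, to pH 8), 1:2 = 1:3, KOH (5 mol% of total acid), MeOH/light petroleum (b.p. 60–80 °C) 4:1, 50 °C
Reagents that add atoms: none
Why: Mixed (crossed) Kolbe electrolysis: the carboxylates of 1 and 2, present through partial neutralisation with KOH, are adsorbed on the platinum anode and oxidised by one electron each to acyloxy radicals, which lose carbon dioxide within nanoseconds to give the primary alkyl radicals 3 and 4 side by side in high local concentration; these combine to the C11–C12 bond of 5, while the cathode forms dihydrogen and regenerates the base. The closest known reaction type is the classical anodic chain extension of a fatty acid with the half-ester of an α,ω-diacid, a standard way to unbranched very-long-chain acids. No ring is closed and no stereocentre is formed. The step needs one-electron (radical) rather than two-electron (carbocation, Hofer–Moest) chemistry, and the substrate secures this: both radicals are primary and unbranched with no α-heteroatom, so their further oxidation is difficult, and smooth platinum, high current density, weakly acidic methanol and a low degree of neutralisation all favour coupling. It needs cross- over homo-coupling, which is statistical; with the cheap half-ester 2 in threefold excess, three of four radicals 3 should on statistical grounds meet a radical 4. It needs chemoselectivity, which is given because the ester group of 2 lies ten methylene groups from the carboxylate and is inert at the anode (methanol can only return the same methyl ester), and because no arene or phenol is present at this stage. Primary alkyl radicals do not rearrange, so 5 has exactly 32 chain carbons, and the three coupling products (the C42 alkane from two radicals 3, the monoester 5 and the C22 diester from two radicals 4) differ in the number of ester groups and should separate on silica with warm heptane/toluene or by crystallisation. The light petroleum is there to keep the paraffinic products in solution and off the anode.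

Step 2
Reactants: 5 methyl dotriacontanoate; 6 tyrosol (4-(2-hydroxyethyl)phenol)
Product: 7 Basalethanolide A (2-(4-hydroxyphenyl)ethyl dotriacontanoate)
Conditions: Novozym 435 (immobilised Candida antarctica lipase B), 6 (3 equiv), 5 Å MS, toluene/2-methyl-2-butanol 4:1, 70 °C; hot filtration, aqueous wash, crystallisation
Reagents that add atoms: none
Why: Lipase-catalysed transesterification: the active-site serine is acylated by the methyl ester 5 with release of methanol, and the acyl-enzyme is then taken over by the primary hydroxyl of 6. The phenolic hydroxyl is not acylated by this enzyme, so no protecting group is needed, and adsorption of methanol on the sieves drives the equilibrium. Chemoselective lipase acylation of tyrosol-type phenolic alcohols with fatty acid alkyl esters is a well-established reaction type; the tertiary co-solvent is not a substrate and serves to dissolve 6.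

## Compound list

1 | docosanoic acid (behenic acid) | CCCCCCCCCCCCCCCCCCCCCC(=O)O | starting material
2 | 12-methoxy-12-oxododecanoic acid (monomethyl dodecanedioate) | COC(=O)CCCCCCCCCCC(=O)O | starting material
3 | henicosyl radical (not isolated) | [CH2]CCCCCCCCCCCCCCCCCCCC | intermediate
4 | 11-methoxy-11-oxoundecyl radical (not isolated) | [CH2]CCCCCCCCCC(=O)OC | intermediate
5 | methyl dotriacontanoate | CCCCCCCCCCCCCCCCCCCCCCCCCCCCCCCC(=O)OC | intermediate
6 | tyrosol, 4-(2-hydroxyethyl)phenol | OCCc1ccc(O)cc1 | starting material
7 | Basalethanolide A, 2-(4-hydroxyphenyl)ethyl dotriacontanoate | CCCCCCCCCCCCCCCCCCCCCCCCCCCCCCCC(=O)OCCc1ccc(O)cc1 | target

## Step count and risk assessment

Total step count: 2. Longest linear sequence: 2 steps (1 + 2 → 5, then 5 + 6 → 7). The route has only two steps, so both are assessed, the key step first.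

**Step 1 (key step).** The most likely failure is fouling of the anode by a film of sparingly soluble paraffinic material. The anode potential then rises and the reaction shifts to two-electron oxidation, giving ethers, alkenes and esters through carbocations. The limited solubility of 1 in methanol works in the same direction. In addition the cross-coupling is statistical, so part of 1 is inevitably lost to homo-coupling, and the waxy products may co-crystallise and separate incompletely.

Fallback (sets out from 1, returns at 5): the neighbouring C10–C11 bond is made by polar, copper-catalysed alkyl–alkyl coupling instead of radical union. 1 is reduced (LiAlH4, THF, reflux) to docosan-1-ol F1, which is converted with 48% aqueous HBr/H2SO4 at 110 °C into 1-bromodocosane F2. F2 gives docosylmagnesium bromide F3 (Mg, THF, 50 °C, used in solution). F3 is coupled with commercial methyl 10-bromodecanoate (COC(=O)CCCCCCCCCBr) under Li2CuCl4 catalysis (3 mol%, THF/NMP, 0 °C) to give 5. The ester should survive because copper-catalysed substitution at the primary bromide is much faster at 0 °C than carbonyl addition of the Grignard reagent.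

**Step 2.** The most likely failure is slow or incomplete acyl transfer. The C32 chain is longer than the acyl channel of the lipase, and 5 and 6 make opposite demands on the solvent at a temperature the enzyme tolerates. The reaction can also stall at equilibrium if methanol is not removed efficiently.

Fallback (sets out from 5, returns at 7): the ester bond is made by activating the alcohol instead of the acyl group. 5 is saponified (KOH, EtOH/toluene, reflux; then aqueous HCl) to dotriacontanoic acid F4, the same compound as A1. F4 is condensed with 6 under Mitsunobu conditions (PPh3, DIAD, THF/toluene, 0 to 40 °C). Only the aliphatic hydroxyl of 6 can form an alkoxyphosphonium ion that undergoes substitution, and the carboxylic acid, far more acidic than the phenol, is the pronucleophile that is deprotonated and attacks. 7 should therefore form without a protecting group.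

## Further compounds

F1 | step 1 | docosan-1-ol | CCCCCCCCCCCCCCCCCCCCCCO
F2 | step 1 | 1-bromodocosane | CCCCCCCCCCCCCCCCCCCCCCBr
F3 | step 1 | docosylmagnesium bromide | CCCCCCCCCCCCCCCCCCCCCC[Mg]Br
F4 | step 2 | dotriacontanoic acid | CCCCCCCCCCCCCCCCCCCCCCCCCCCCCCCC(=O)O
A1 | alternative 1 | dotriacontanoic acid | CCCCCCCCCCCCCCCCCCCCCCCCCCCCCCCC(=O)O
A2 | alternative 2 | 4-(2-bromoethyl)phenol | Oc1ccc(CCBr)cc1
A3 | alternative 2 | spiro[2.5]octa-4,7-dien-6-one | O=C1C=CC2(CC2)C=C1
A4 | alternative 3 | methyl (13Z)-docos-13-enoate (methyl erucate) | CCCCCCCC/C=C\CCCCCCCCCCCC(=O)OC
A5 | alternative 3 | icos-1-ene | C=CCCCCCCCCCCCCCCCCCC
A6 | alternative 3 | methyl dotriacont-13-enoate (E/Z mixture) | CCCCCCCCCCCCCCCCCCC=CCCCCCCCCCCCC(=O)OC
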